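I took the sum Q + J + X + L to stay at the charge of Q, and so reckoned L as the difference of the readings. I counted one E for each J or X and two for each L.

| flask | Q | E | remark | time |
|---|---|---|---|---|
| Wednesday's | 7 mM | 1.2 equiv | run made earlier |  |
| Friday's | 28 mM | 1.2 equiv | run made earlier |  |
| Saturday's | 14 mM | 0.60 equiv | run made earlier |  |
| flask | 14 mM | 1.20 equiv |  | 6.0 h |

| run | time / h | Q / % | J / % | X / % |
|---|---|---|---|---|
| Wednesday's | 0.250 | 69.1 | 23.7 | 1.0 |
| Wednesday's | 0.500 | 61.4 | 27.5 | 2.7 |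
| Wednesday's | 0.833 | 59.1 | 29.2 | 2.7 |
| Wednesday's | 1.33 | 57.5 | 29.3 | 2.8 |
| Wednesday's | 2.00 | 58.3 | 28.4 | 2.6 |
| Wednesday's | 4.00 | 57.9 | 28.9 | 2.2 |
| Friday's | 0.667 | 36.8 | 33.4 | 3.7 |
| Friday's | 1.33 | 37.1 | 33.6 | 4.1 |
| Friday's | 2.00 | 37.0 | 33.8 | 3.6 |
| Friday's | 2.50 | 37.6 | 33.5 | 3.2 |
| Friday's | 3.00 | 37.2 | 33.8 | 3.8 |
| Friday's | 4.00 | 36.6 | 34.5 | 3.9 |
| Saturday's | 0.333 | 72.0 | 21.4 | 1.2 |
| Saturday's | 0.833 | 67.8 | 23.8 | 1.2 |
| Saturday's | 1.50 | 69.0 | 23.6 | 2.3 |
| Saturday's | 2.50 | 68.0 | 24.0 | 2.4 |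
| Saturday's | 4.00 | 68.3 | 23.7 | 0.9 |

(scatter of a reading: 0.5 percentage points)

- how much Q there is at 6.0 h, in percent of the Q charged
- how much J there is at 6.0 h, in percent of the Q charged
- how much X there is at 6.0 h, in percent of the Q charged
- how much L there is at 6.0 h, in percent of the Q charged

I read the time scales first. On the shortest rung Q fell: Wednesday's run stood at 69.1% by 0.250 h. On the next rung the change ended: Wednesday's run was flat by 1.33 h, Friday's by its first reading at 0.667 h. On the longest rung, out to 4.00 h, Friday's readings only scattered. So I placed the flask at 6.0 h on the flat part, and the question became how much E the flat state had spent. Per Q charged, that is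

s = 2(100% − Q) − J − X.

With e the equivalents charged, w = s/(e − s) sets E spent on adducts against E not so spent. From the last readings:

Wednesday's, 7 mM: s = 53.1%, w = 0.794

Friday's, 28 mM: s = 88.4%, w = 2.80

The flask has the same equivalents, and its 14 mM is the geometric mean of those two charges, so I took the geometric mean of w as well:

w = 1.49

This spending ratio gave s = e·w/(1 + w) = 71.8%. Taking J + X as the mean of the two runs, 34.8%, the balance gave Q = 46.7% and L = 18.5%.

The forecast, holding that “these are equilibria”, said Q 46.2%, J 32.6%, X 3.1%, L 18.1%. My Q was higher by 0.50 percentage points, still below the top of its range, 47.6%.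

The flask gave Q 46.1%, J 32.8%, X 3.31%, L 17.7%, by this scheme:

    Q + E → J + G (k = 4.78 M⁻¹ min⁻¹)
    Q + E → X + G (k = 0.327 M⁻¹ min⁻¹)
    E + J → L + G (k = 5.33 M⁻¹ min⁻¹)
    E + X → L + G (k = 0.485 M⁻¹ min⁻¹)
    E → Z (k = 0.0448 min⁻¹)

At 6.00 h E stood in this flask at 0% of its charge, less than Q's 46%, and E was the limiting reagent. In this flask G counts E spent on adducts and Z the rest, so G 10.0 mM over Z 6.78 mM is w = 1.47. In the neighbour flask with 5.6 mM of Q, the same balance on Q 62.3%, J 27.3% and X 2.36% gives s = 45.8% and w = 0.617, less than the 1.49 I had carried for the 14 mM flask.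

The runs stem from a simulated flask with constants of no real substance; the scatter is artificial.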